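**Plan**

- Retrosynthetic cuts, in order: the C5'–Br bond of ring B; then the C1'–C2' and C4'–C5' bonds of ring B together; then the aryl O–CH2 ether bond; last the C2–Br and C4–Br bonds of ring A.
- Enabling feature: in ring B the hydroxyl carbon C6' lies between the aryloxy carbon C1' and C5', with Br on C3' para to it. C1'–C6'–C5' therefore maps onto an aryloxyacetone and C2'–C3'–C4' onto 2-bromomalonaldehyde.
- Forward: ring A is bought as an arene and brominated, the acetonyl ether is attached, ring B is built by a [3+3] double aldol benzannulation, and the fifth bromine is placed ortho to the new hydroxyl.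
- Stereochemistry: none to set; the target is achiral.

Key step: step 3

Remark: the target has no stereocentre and its diaryl ether bonds rotate freely, so it is one achiral compound. Ring A is numbered C1 (ether carbon) to C6 (methoxy carbon); ring B is numbered C1' (ether carbon) to C6' (hydroxyl carbon).

**Route**

Step 1
Reactants: 1 5-bromo-2-methoxyphenol
Product: 2 2,3,4-tribromo-6-methoxyphenol
Conditions: Br2 (2.05 equiv), AcOH, rt
Reagents that add atoms: bromine, BrBr
Why: Electrophilic aromatic bromination, in which the free hydroxyl is the strongest director and should send the two bromines to its open ortho (C2) and para (C4) positions, while the last C–H (C5, ortho to methoxy only and next to bromine) is too deactivated to react with two equivalents.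

Step 2
Reactants: 2 2,3,4-tribromo-6-methoxyphenol; 3 chloroacetone
Product: 4 1-(2,3,4-tribromo-6-methoxyphenoxy)propan-2-one
Conditions: K2CO3, DMF, 50 °C
Reagents that add atoms: none
Why: Williamson ether synthesis, in which the acidic tribromophenol is fully ionised by carbonate and its oxygen displaces chloride from the activated α-chloro ketone by SN2, C-alkylation being excluded because every ortho and para position is substituted.

Step 3
Reactants: 4 1-(2,3,4-tribromo-6-methoxyphenoxy)propan-2-one; 5 2-bromomalonaldehyde
Product: 8 4-bromo-2-(2,3,4-tribromo-6-methoxyphenoxy)phenol, via open-chain keto enal 6 (not isolated), via cyclohexadienone tautomer 7 (not isolated)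
Conditions: 5 (1.5 equiv), NaOH (3.5 equiv), EtOH/THF/H2O, slow addition of 4, 0 → 50 °C; then aq. HCl
Reagents that add atoms: none
Why: Proposed new method: hydroxide enolises 4 at the more acidic aryloxymethylene carbon, this enolate adds to one formyl carbon of 5 and loses water to give keto enal 6 (C1'–C2' bond), the methyl enolate of 6 then closes onto the second formyl carbon (C4'–C5' bond), and loss of a second water gives dienone 7, which tautomerises irreversibly to the phenoxide of 8 with the former ketone oxygen on C6' and bromine para to it on C3'. The closest known reaction type is the alkali-mediated [3+3] benzannulation of ketones having two enolisable α-carbons with sodium nitromalonaldehyde or 2-substituted vinamidinium salts to 4-substituted phenols; a 2-bromo three-carbon unit combined with an α-aryloxy ketone has not been demonstrated. Ring B closes by an intramolecular aldol in the 6-(enolendo)-exo-trig mode, and the cis relationship of acetyl group and enal arm that this needs is accessible because the C1'=C2' geometry of 6 equilibrates through its delocalised dienolate. No stereocentre is created. The step needs cross-condensation to beat ketone self-aldol and needs the C–Br bond to survive: 5 is held in excess as its enolate, which is too stabilised to self-condense, while 4 is added slowly, self-aldol of 4 is reversible whereas aromatisation is not, and in 5, 6 and the phenoxide the bromine sits on an sp2 carbon where substitution is not available. Only one ring constitution can form because both α-carbons of 4 are used whichever reacts first.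

Step 4
Reactants: 8 4-bromo-2-(2,3,4-tribromo-6-methoxyphenoxy)phenol
Product: 9 2,4-dibromo-6-(2,3,4-tribromo-6-methoxyphenoxy)phenol
Conditions: NBS (1.0 equiv), i-Pr2NH (10 mol%), CH2Cl2, 0 °C → rt
Reagents that add atoms: N-bromosuccinimide, O=C1CCC(=O)N1Br
Why: Amine-catalysed ortho-bromination of a phenol with NBS (electrophilic aromatic substitution), in which C5' is the only free position ortho or para to the ring-B hydroxyl, this hydroxyl activates far more strongly than the aryloxy oxygen tied to the electron-poor ring A, and ring A with three bromines should stay untouched.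

**Compound list**

1 | 5-bromo-2-methoxyphenol | COc1ccc(Br)cc1O | starting material
2 | 2,3,4-tribromo-6-methoxyphenol | COc1cc(Br)c(Br)c(Br)c1O | intermediate
3 | chloroacetone | CC(=O)CCl | starting material
4 | 1-(2,3,4-tribromo-6-methoxyphenoxy)propan-2-one | COc1cc(Br)c(Br)c(Br)c1OCC(C)=O | intermediate
5 | 2-bromomalonaldehyde | O=CC(Br)C=O | starting material
6 | 2-bromo-5-oxo-4-(2,3,4-tribromo-6-methoxyphenoxy)hex-3-enal (open-chain keto enal, not isolated) | COc1cc(Br)c(Br)c(Br)c1OC(=CC(Br)C=O)C(C)=O | intermediate
7 | 4-bromo-2-(2,3,4-tribromo-6-methoxyphenoxy)cyclohexa-2,5-dien-1-one (dienone tautomer, not isolated) | COc1cc(Br)c(Br)c(Br)c1OC1=CC(Br)C=CC1=O | intermediate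
8 | 4-bromo-2-(2,3,4-tribromo-6-methoxyphenoxy)phenol | COc1cc(Br)c(Br)c(Br)c1Oc1cc(Br)ccc1O | intermediate
9 | 2,4-dibromo-6-(2,3,4-tribromo-6-methoxyphenoxy)phenol | COc1cc(Br)c(Br)c(Br)c1Oc1cc(Br)cc(Br)c1O | target

**Step count and risks**

Total step count: 4. Longest linear sequence: 4 (1 → 2 → 4 → 8 → 9).

Steps most likely to fail:

Step 3. The ketone enolate may engage the weakly electrophilic bromomalonaldehyde anion too slowly, so that self-condensation of the ketone or loss of bromide from the three-carbon unit takes over, or the sequence may stall after the first condensation. The fallback builds ring B from a preformed arene and sets out from 2. Nucleophilic aromatic substitution of 2 on 4-bromo-2-fluorobenzaldehyde (O=Cc1ccc(Br)cc1F; K2CO3, DMAc, 120 °C) should displace the fluoride ortho to the formyl group and give 4-bromo-2-(2,3,4-tribromo-6-methoxyphenoxy)benzaldehyde F1. Baeyer–Villiger oxidation with mCPBA in CH2Cl2, where the ortho-oxygenated aryl group migrates, should give 4-bromo-2-(2,3,4-tribromo-6-methoxyphenoxy)phenyl formate F2. Methanolysis (K2CO3, MeOH, rt) should free the phenol, and the route is rejoined at 8.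

Step 4. Bromination may stray to C4', para to the ether oxygen, or run on to a second substitution. The fallback marks C5' with a carbon substituent before the halogen enters; it sets out from 8. Magnesium-mediated ortho-formylation (MgCl2, Et3N, paraformaldehyde, MeCN, reflux), which is confined to the position ortho to the phenoxide, should give 5-bromo-2-hydroxy-3-(2,3,4-tribromo-6-methoxyphenoxy)benzaldehyde F3. Pinnick oxidation (NaClO2, NaH2PO4, 2-methyl-2-butene, t-BuOH/H2O) should give 5-bromo-2-hydroxy-3-(2,3,4-tribromo-6-methoxyphenoxy)benzoic acid F4. Ipso-bromodecarboxylation of this salicylic acid with Br2 (1 equiv) in aqueous AcOH should replace the carboxyl group by bromine and arrive at 9.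

Step 2. Base-induced self-condensation of chloroacetone may outpace O-alkylation of the hindered, weakly nucleophilic phenoxide. The fallback sets out from 2 and uses a non-enolisable electrophile, unveiling the ketone afterwards. Alkylation with propargyl bromide (C#CCBr; K2CO3, DMF, rt) should give 1,2,3-tribromo-5-methoxy-4-(prop-2-yn-1-yloxy)benzene F5. Gold(I)-catalysed Markovnikov hydration of the terminal alkyne (Ph3PAuCl/AgOTf, aqueous dioxane, 60 °C) should then give the methyl ketone, and the route is rejoined at 4. Cyclisation onto the arene is excluded because both ortho positions are occupied.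

**Further compounds**

F1 | step 3 | 4-bromo-2-(2,3,4-tribromo-6-methoxyphenoxy)benzaldehyde | COc1cc(Br)c(Br)c(Br)c1Oc1cc(Br)ccc1C=O
F2 | step 3 | 4-bromo-2-(2,3,4-tribromo-6-methoxyphenoxy)phenyl formate | COc1cc(Br)c(Br)c(Br)c1Oc1cc(Br)ccc1OC=O
F3 | step 4 | 5-bromo-2-hydroxy-3-(2,3,4-tribromo-6-methoxyphenoxy)benzaldehyde | COc1cc(Br)c(Br)c(Br)c1Oc1cc(Br)cc(C=O)c1O
F4 | step 4 | 5-bromo-2-hydroxy-3-(2,3,4-tribromo-6-methoxyphenoxy)benzoic acid | COc1cc(Br)c(Br)c(Br)c1Oc1cc(Br)cc(C(=O)O)c1O
F5 | step 2 | 1,2,3-tribromo-5-methoxy-4-(prop-2-yn-1-yloxy)benzene | COc1cc(Br)c(Br)c(Br)c1OCC#C
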